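On a small charge of L you can see the loss plainly: the midnight run, at 0.10 M, falls from 88.7% Q at 40.0 min to 79.4% at 80.0 min. The two earlier runs and the new flask stand here:

| setting | midnight | noon | flask |
|---|---|---|---|
| L | 0.10 M | 0.15 M | 0.20 M |
| D | 83 mM (held) | 83 mM (held) | 83 mM (held) |
| remark | run made earlier | run made earlier |  |
| time |  |  | 1.0 h |

- midnight (time / min: Q / %, E / %): 20.0: 89.7, 86.0; 40.0: 88.7, 86.5; 50.0: 87.4, 83.9; 80.0: 79.4, 79.2
- noon (time / min: Q / %, E / %): 20.0: 88.7, 85.4; 40.0: 89.8, 91.2; 50.0: 89.8, 90.3; 80.0: 86.8, 84.6

(standard deviation of a reading: 1 percentage point)

- what is said of Q includes E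
- E is a solid; its amount is given per volume of the solution
- the earlier runs were read with a standard deviation of 1 percentage point
- at the start none of D is in solution
- X is what D becomes in solution

- how much Q and E together there is at 1.0 h, in percent of the L charged
- concentration of X in solution at 1.0 h, in percent of saturation

Build the flask up step by step. Take the main step by itself: L, the limiting reagent while D is held, turns into Q, and the yield stands at 100%, the zero of your scale. Add the crystals and that number stays, since E is counted inside Q, though nearly all of the Q in the midnight run at 80.0 min is E.

Now add the loss, and measure it in concentration. Call the shortfall the mM of charged L not standing as Q, read at 1.0 h on a straight line between the last two readings. The midnight run gives 15.3 mM and the noon run 16.8 mM, readings with a scatter of 1 percentage point. I carry their mean, 16.0 mM, over to the flask at this hour as an estimate.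

The noon run made Q at 6.65 mM min⁻¹ on average over its first 20.0 min. At that pace the flask's charge needs 30.1 min, shorter than the hour asked. My reckoning for the flask is therefore 92.0%.

The forecast says 90% for Q and E together, lower than my 92.0%, and 97% of saturation for X. Of the loss, which it takes as a rate in mM per minute, it writes: “it is roughly fixed in absolute terms and smaller in percent at higher charge”.

The flask gives 91.0% for Q and E together and 98.8% of saturation for X, both within the margin.

    D ⇌ X, rate k1*(csat - [X]) (kL = 0.00317 s⁻¹)
    L + X → Q (k = 0.0866 L mol⁻¹ s⁻¹)
    X + Q → J (k = 0.0175 L mol⁻¹ s⁻¹)
    E ⇌ Q, rate k4*(cs4 - [Q]) while solid is left; crystals form when [Q] > cs4 (solubility = 2.40 mM, k = 0.00850 s⁻¹)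

In the flask at 1.00 h, the distance from the zero of the scale is 17.9 mM, more than the carried 16.0 mM, with L at 0% and J at 8.96%. Now lower the charge to 0.12 M, holding the time and the rest. Carried here as well, 16.0 mM is a larger share of this smaller charge than of the flask's, and the reckoning gives 86.7%. That neighbour flask gives 86.5%, with L at 0% and J at 13.5%.

The data stem from a simulated flask for an exercise.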